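Saturday's run at 5 mM and Thursday's at 20 mM lie over each other, so the new flask at 10 mM can be read from them without a correction for concentration. What stands open is how the ratio of target to isomer of the product A moves with time.

| flask | starting material | remark | time |
|---|---|---|---|
| Saturday's | 5 mM | run made earlier |  |
| Thursday's | 20 mM | run made earlier |  |
| flask | 10 mM |  | 1.0 h |

| run | time / min | target / % | isomer of the product A / % |
|---|---|---|---|
| Saturday's | 3.00 | 32.1 | 11.6 |
| Saturday's | 5.00 | 36.7 | 15.1 |
| Saturday's | 8.00 | 43.1 | 15.5 |
| Saturday's | 12.0 | 47.2 | 17.1 |
| Saturday's | 20.0 | 46.6 | 16.6 |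
| Saturday's | 40.0 | 47.8 | 18.3 |
| Thursday's | 2.50 | 29.1 | 6.8 |
| Thursday's | 8.00 | 43.1 | 16.6 |
| Thursday's | 12.0 | 45.7 | 17.8 |
| Thursday's | 20.0 | 48.3 | 18.5 |
| Thursday's | 30.0 | 50.0 | 17.4 |
| Thursday's | 40.0 | 45.9 | 16.4 |

(scatter of a reading: 1 percentage point)

- the numbers in the tables scatter by 1 percentage point (one standard deviation)

* ratio of target to isomer of the product A at 4.0 s
* ratio of target to isomer of the product A at 1.0 h
* which of target and isomer of the product A there is more of at 1.0 h

The first chemist holds that the two products form side by side, so their ratio is flat. The readings from 20.0 min on, pooled over both runs, give 2.74, and Saturday's first reading, at 3.00 min, already gives 2.77.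

The second chemist holds that the isomer of the product A is made from something that must itself be made first. Such a product starts with zero slope, so while it is young the ratio falls as one over time, and ratio times time stays constant: call this the lag product. Thursday's earliest reading, at 2.50 min, gives a ratio of 4.28 and so a lag product of 10.7 min.

The first objects that this rests on 6.8% of isomer, read with a scatter of 1 percentage point. That is fair, though a flat ratio would have put that reading at 10.6%. The falling ratio must meet the plateau somewhere, and lag product over plateau ratio puts the meeting at 3.91 min, the crossing time, where kinetic control gives way to thermodynamic control. Saturday's first reading comes just before it, and its 2.77 stands below the 3.57 of the rule, so the lag product is a rough figure.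

I side with the second. At 4.0 s, far earlier than the crossing, my reckoning gives 160; at 1.0 h, far later, it gives 2.74, with target ahead.

The forecast takes the first side, with 2.7 at 4.0 s, 2.7 at 1.0 h and target ahead: “Saturday's isomer shows no lag behind target, which favours parallel formation.”

The flask gives 110 at 4.0 s and 2.78 at 1.0 h, with target ahead, 48.0% against 17.3%.

    isomer of the product A ⇌ isomer of the product B (K = 1.47, k = 0.00182 s⁻¹)
    starting material ⇌ target (K = 5.10, k = 0.00768 s⁻¹)
    target ⇌ isomer of the product A (K = 0.360, k = 3.34 × 10⁻⁴ s⁻¹)
    isomer of the product B ⇌ starting material (k = 0.00962 s⁻¹)

At 1.8 min, earlier than the crossing at 3.91 min, the flask holds 26.5% of target and 5.71% of isomer of the product A, a ratio of 4.64. At 6 min, later than the crossing, this flask holds 40.0% of target and 14.0% of isomer of the product A, a ratio of 2.86, and there the first chemist's flat ratio describes it. The neighbour charged with 40 mM gives 110 at 4.0 s, before the crossing, and 2.78 at 1.0 h, after it.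

(The readings are simulated from invented constants, noise included.)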